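**Strategy.** The bicyclic core is disconnected at C4a–C7a, C5–C6 and C6–C7 of the cyclopenta[c]pyridine. The oxygenated C6, flanked by C5 and C7 and facing the C4a–C7a fusion bond, is the carbonyl carbon of a Pauson–Khand cyclopentenone. One cobalt-mediated [2+2+1] reaction of an N-tethered 1,7-enyne with CO closes the piperidine and the cyclopentenone together and sets C7 and C7a. The precursor is a methyl carbamate carrying an (R)-2-methylbut-3-ynyl arm (the C4 stereocentre, from the chiral pool) and an (E)-crotyl arm; its carbamate carbon later becomes the N-methyl group. Hydrogenation, hydride reduction and a Mitsunobu esterification with inversion at C6 with a citronellol-derived acid complete the target.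

Key step: step 5

Remark: ring atoms are numbered as in cyclopenta[c]pyridine (C1, N2, C3, C4, C4a, C5, C6, C7, C7a); amine 2 is assumed to be used as its geometrically pure free base.

Step 1
Reactants: 1 (2R)-3-bromo-2-methylpropan-1-ol; 2 (2E)-but-2-en-1-amine
Product: 3 (2S)-3-{[(2E)-but-2-en-1-yl]amino}-2-methylpropan-1-ol
Conditions: 2 (4 equiv), MeCN, 70 °C, sealed vessel; aq. NaOH work-up, excess 2 distilled off
Reagents that add atoms: none
Why: SN2 amination of a primary bromide by an excess of primary amine, which suppresses double alkylation; the stereocentre is one carbon away from the reacting centre and is untouched (R becomes S only through the priority rules).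

Step 2
Reactants: 3 (2S)-3-{[(2E)-but-2-en-1-yl]amino}-2-methylpropan-1-ol
Product: 4 methyl N-[(2E)-but-2-en-1-yl]-N-[(2S)-3-hydroxy-2-methylpropyl]carbamate
Conditions: ClCO2Me (1.05 equiv), NaHCO3, CH2Cl2/H2O, 0 °C
Reagents that add atoms: methyl chloroformate, COC(=O)Cl
Why: Schotten–Baumann carbamoylation is selective for the secondary amine over the primary alcohol, and the methoxycarbonyl group tolerates cobalt carbonyl chemistry and is reduced to the N-methyl group in step 7.

Step 3
Reactants: 4 methyl N-[(2E)-but-2-en-1-yl]-N-[(2S)-3-hydroxy-2-methylpropyl]carbamate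
Product: 5 methyl N-[(2E)-but-2-en-1-yl]-N-[(2S)-2-methyl-3-oxopropyl]carbamate
Conditions: TEMPO (10 mol%), PhI(OAc)2 (1.1 equiv), CH2Cl2, rt; carried on crude
Reagents that add atoms: none
Why: Oxoammonium (TEMPO/PhI(OAc)2) oxidation of a primary alcohol stops at the aldehyde under non-basic conditions, so the α-stereocentre, the alkene and the carbamate should stay intact.

Step 4
Reactants: 5 methyl N-[(2E)-but-2-en-1-yl]-N-[(2S)-2-methyl-3-oxopropyl]carbamate
Product: 6 methyl N-[(2E)-but-2-en-1-yl]-N-[(2R)-2-methylbut-3-yn-1-yl]carbamate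
Conditions: dimethyl (1-diazo-2-oxopropyl)phosphonate (1.3 equiv), K2CO3 (2 equiv), MeOH, 0 °C to rt
Reagents that add atoms: dimethyl (1-diazo-2-oxopropyl)phosphonate (Ohira–Bestmann reagent), CC(=O)C(=[N+]=[N-])P(=O)(OC)OC
Why: Seyferth–Gilbert homologation in the Ohira–Bestmann variant converts α-methyl aldehydes of this kind into terminal alkynes under mild carbonate/methanol conditions that normally preserve configuration; the stereocentre is retained (descriptor R through the priority change).

Step 5
Reactants: 6 methyl N-[(2E)-but-2-en-1-yl]-N-[(2R)-2-methylbut-3-yn-1-yl]carbamate; 7 dicobalt octacarbonyl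
Product: 9 methyl (4R,7S,7aS)-4,7-dimethyl-6-oxo-1,3,4,6,7,7a-hexahydro-2H-cyclopenta[c]pyridine-2-carboxylate, via hexacarbonyldicobalt alkyne complex 8 (not isolated)
Conditions: Co2(CO)8 (1.1 equiv), ClCH2CH2Cl, rt, 1 h; then n-BuSMe (3.5 equiv), 83 °C
Reagents that add atoms: carbon monoxide (one CO ligand of 7), [C-]#[O+]
Why: The alkyne forms its Co2(CO)6 complex 8; sulfide-assisted loss of CO lets the crotyl alkene coordinate and insert into a Co–C bond (C4a–C7a), after which CO insertion and reductive elimination forge C6–C7 and C5–C6, i.e. an intramolecular Pauson–Khand reaction, whose closest precedent is the cobalt-mediated cyclisation of carbamate- or sulfonamide-tethered 1,7-enynes. The piperidine closes in a 6-exo mode (C4a and C7a become ring atoms, C5 and C7 stay outside it), and the cyclopentenone closes by the carbonylative [2+2+1] step from the cobaltacycle. C7 is set relative to C7a by suprafacial addition across the E-alkene, which places the C7 methyl trans to the C7a–C1 bond. C7a is set relative to C4 by a chair-like insertion with the C4 methyl pseudo-equatorial, giving H-4 and H-7a cis; the unsubstituted alkyne terminus keeps allylic strain against that methyl small. Regiochemistry needs no control because the tether forces the carbonyl between C5 and C7; the selectivity required is the facial one at the alkene, and both new centres are also the thermodynamically preferred ones (C7 is α and C7a is γ to the ketone), so minor epimers could be equilibrated with base.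

Step 6
Reactants: 9 methyl (4R,7S,7aS)-4,7-dimethyl-6-oxo-1,3,4,6,7,7a-hexahydro-2H-cyclopenta[c]pyridine-2-carboxylate
Product: 10 methyl (4R,4aS,7S,7aR)-4,7-dimethyl-6-oxooctahydro-2H-cyclopenta[c]pyridine-2-carboxylate
Conditions: H2 (1 atm), 10% Pd/C, EtOAc, rt
Reagents that add atoms: none
Why: Heterogeneous hydrogenation of the C4a=C5 enone bond should deliver hydrogen to the convex face that carries H-7a (the piperidine ring leaves C7a on the other face), which sets C4a with H-4a cis to H-7a and gives the cis-fused ketone.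

Step 7
Reactants: 10 methyl (4R,4aS,7S,7aR)-4,7-dimethyl-6-oxooctahydro-2H-cyclopenta[c]pyridine-2-carboxylate
Product: 12 (4R,4aS,6S,7S,7aR)-2,4,7-trimethyloctahydro-1H-cyclopenta[c]pyridin-6-ol, via hydroxy carbamate 11 (not isolated)
Conditions: LiAlH4 (4 equiv), THF, −78 to 0 °C; then reflux; aq. NaOH work-up
Reagents that add atoms: none
Why: In this LiAlH4 reduction the small hydride should first add to the C6 ketone from the convex face (syn to H-4a and H-7a), which sets C6 as the (6S) alkoxide with oxygen on the concave face and trans to the C7 methyl, and on heating the methyl carbamate is reduced to the N-methyl amine.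

Step 8
Reactants: 13 (S)-citronellol
Product: 14 tert-butyl{[(3S)-3,7-dimethyloct-6-en-1-yl]oxy}dimethylsilane
Conditions: TBSCl (1.1 equiv), imidazole (1.5 equiv), CH2Cl2, rt
Reagents that add atoms: tert-butyldimethylsilyl chloride, CC(C)(C)[Si](C)(C)Cl
Why: Standard silylation of a primary alcohol, giving a TBS ether that masks the hydroxyl through ozonolysis, olefination, saponification and the Mitsunobu reaction.

Step 9
Reactants: 14 tert-butyl{[(3S)-3,7-dimethyloct-6-en-1-yl]oxy}dimethylsilane
Product: 16 (4S)-6-[(tert-butyldimethylsilyl)oxy]-4-methylhexanal, via ozonide 15 (not isolated)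
Conditions: O3, CH2Cl2, −78 °C; then PPh3, −78 °C to rt
Reagents that add atoms: ozone, [O-][O+]=O
Why: Ozonolysis with reductive work-up cleaves the only alkene to the aldehyde and acetone, and the remote stereocentre is unaffected.

Step 10
Reactants: 16 (4S)-6-[(tert-butyldimethylsilyl)oxy]-4-methylhexanal
Product: 17 ethyl (2E,6S)-8-[(tert-butyldimethylsilyl)oxy]-2,6-dimethyloct-2-enoate
Conditions: Ph3P=C(CH3)CO2Et (1.3 equiv), CH2Cl2, rt to 40 °C
Reagents that add atoms: ethyl 2-(triphenyl-λ5-phosphanylidene)propanoate, CCOC(=O)C(C)=P(c1ccccc1)(c1ccccc1)c1ccccc1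
Why: Wittig olefination with a stabilised α-methyl ylide should give the (E)-trisubstituted enoate, as is general for such ylides with unhindered aldehydes.

Step 11
Reactants: 17 ethyl (2E,6S)-8-[(tert-butyldimethylsilyl)oxy]-2,6-dimethyloct-2-enoate
Product: 18 (2E,6S)-8-[(tert-butyldimethylsilyl)oxy]-2,6-dimethyloct-2-enoic acid
Conditions: LiOH·H2O (3 equiv), THF/MeOH/H2O, rt; cold 1 M HCl to pH 4
Reagents that add atoms: lithium hydroxide, [Li+].[OH-]
Why: Saponification of the ethyl ester at room temperature is tolerated by a primary TBS ether, and brief mild acidification liberates the acid without desilylation.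

Step 12
Reactants: 12 (4R,4aS,6S,7S,7aR)-2,4,7-trimethyloctahydro-1H-cyclopenta[c]pyridin-6-ol; 18 (2E,6S)-8-[(tert-butyldimethylsilyl)oxy]-2,6-dimethyloct-2-enoic acid
Product: 19 (4R,4aS,6R,7S,7aR)-2,4,7-trimethyloctahydro-1H-cyclopenta[c]pyridin-6-yl (2E,6S)-8-[(tert-butyldimethylsilyl)oxy]-2,6-dimethyloct-2-enoate
Conditions: 18 (1.5 equiv), PPh3 (2 equiv), DIAD (2 equiv), THF, 0 °C to rt
Reagents that add atoms: none
Why: In the Mitsunobu esterification the (6S) oxyphosphonium is displaced by the carboxylate of 18 in an SN2 step from the open convex face, which inverts C6 to the (6R) configuration of the target.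

Step 13
Reactants: 19 (4R,4aS,6R,7S,7aR)-2,4,7-trimethyloctahydro-1H-cyclopenta[c]pyridin-6-yl (2E,6S)-8-[(tert-butyldimethylsilyl)oxy]-2,6-dimethyloct-2-enoate
Product: 20 (4R,4aS,6R,7S,7aR)-2,4,7-trimethyloctahydro-1H-cyclopenta[c]pyridin-6-yl (2E,6S)-8-hydroxy-2,6-dimethyloct-2-enoate
Conditions: HF·pyridine, THF/pyridine, 0 °C to rt; aq. NaHCO3 work-up
Reagents that add atoms: none
Why: Fluoride-mediated cleavage of the primary TBS ether with buffered HF·pyridine should leave the conjugated ester, the alkene geometry and the tertiary amine untouched.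

**Compound list**

1 | (2R)-3-bromo-2-methylpropan-1-ol | OC[C@@H](C)CBr | starting material
2 | (2E)-but-2-en-1-amine | C/C=C/CN | starting material
3 | (2S)-3-{[(2E)-but-2-en-1-yl]amino}-2-methylpropan-1-ol | OC[C@@H](C)CNC/C=C/C | intermediate
4 | methyl N-[(2E)-but-2-en-1-yl]-N-[(2S)-3-hydroxy-2-methylpropyl]carbamate | OC[C@@H](C)CN(C(=O)OC)C/C=C/C | intermediate
5 | methyl N-[(2E)-but-2-en-1-yl]-N-[(2S)-2-methyl-3-oxopropyl]carbamate | O=C[C@@H](C)CN(C(=O)OC)C/C=C/C | intermediate
6 | methyl N-[(2E)-but-2-en-1-yl]-N-[(2R)-2-methylbut-3-yn-1-yl]carbamate | C#C[C@@H](C)CN(C(=O)OC)C/C=C/C | intermediate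
7 | dicobalt octacarbonyl | [C-]#[O+].[C-]#[O+].[C-]#[O+].[C-]#[O+].[C-]#[O+].[C-]#[O+].[C-]#[O+].[C-]#[O+].[Co].[Co] | starting material
8 | hexacarbonyldicobalt complex of the alkyne of 6 (Co2C2 tetrahedrane core) | O=C=[Co]12(=C=O)(=C=O)[Co]3(=C=O)(=C=O)(=C=O)C1([H])C23[C@@H](C)CN(C(=O)OC)C/C=C/C | intermediate
9 | methyl (4R,7S,7aS)-4,7-dimethyl-6-oxo-1,3,4,6,7,7a-hexahydro-2H-cyclopenta[c]pyridine-2-carboxylate | O=C1C=C2[C@@H](CN(C(=O)OC)C[C@@H]2C)[C@@H]1C | intermediate
10 | methyl (4R,4aS,7S,7aR)-4,7-dimethyl-6-oxooctahydro-2H-cyclopenta[c]pyridine-2-carboxylate | O=C1C[C@@H]2[C@@H](CN(C(=O)OC)C[C@@H]2C)[C@@H]1C | intermediate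
11 | methyl (4R,4aS,6S,7S,7aR)-6-hydroxy-4,7-dimethyloctahydro-2H-cyclopenta[c]pyridine-2-carboxylate (present as its aluminium alkoxide) | O[C@H]1C[C@@H]2[C@@H](CN(C(=O)OC)C[C@@H]2C)[C@@H]1C | intermediate
12 | (4R,4aS,6S,7S,7aR)-2,4,7-trimethyloctahydro-1H-cyclopenta[c]pyridin-6-ol | O[C@H]1C[C@@H]2[C@@H](CN(C)C[C@@H]2C)[C@@H]1C | intermediate
13 | (S)-citronellol, (3S)-3,7-dimethyloct-6-en-1-ol | C[C@@H](CCC=C(C)C)CCO | starting material
14 | tert-butyl{[(3S)-3,7-dimethyloct-6-en-1-yl]oxy}dimethylsilane | C[C@@H](CCC=C(C)C)CCO[Si](C)(C)C(C)(C)C | intermediate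
15 | tert-butyl{[(3S)-5-(5,5-dimethyl-1,2,4-trioxolan-3-yl)-3-methylpentyl]oxy}dimethylsilane (ozonide, mixture at the trioxolane carbon) | C[C@@H](CCC1OOC(C)(C)O1)CCO[Si](C)(C)C(C)(C)C | intermediate
16 | (4S)-6-[(tert-butyldimethylsilyl)oxy]-4-methylhexanal | C[C@@H](CCC=O)CCO[Si](C)(C)C(C)(C)C | intermediate
17 | ethyl (2E,6S)-8-[(tert-butyldimethylsilyl)oxy]-2,6-dimethyloct-2-enoate | CCOC(=O)/C(C)=C/CC[C@H](C)CCO[Si](C)(C)C(C)(C)C | intermediate
18 | (2E,6S)-8-[(tert-butyldimethylsilyl)oxy]-2,6-dimethyloct-2-enoic acid | OC(=O)/C(C)=C/CC[C@H](C)CCO[Si](C)(C)C(C)(C)C | intermediate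
19 | (4R,4aS,6R,7S,7aR)-2,4,7-trimethyloctahydro-1H-cyclopenta[c]pyridin-6-yl (2E,6S)-8-[(tert-butyldimethylsilyl)oxy]-2,6-dimethyloct-2-enoate | C/C(=C\CC[C@H](C)CCO[Si](C)(C)C(C)(C)C)C(=O)O[C@@H]1C[C@@H]2[C@@H](CN(C)C[C@@H]2C)[C@@H]1C | intermediate
20 | (4R,4aS,6R,7S,7aR)-2,4,7-trimethyloctahydro-1H-cyclopenta[c]pyridin-6-yl (2E,6S)-8-hydroxy-2,6-dimethyloct-2-enoate | C/C(=C\CC[C@H](C)CCO)C(=O)O[C@@H]1C[C@@H]2[C@@H](CN(C)C[C@@H]2C)[C@@H]1C | target

**Step count.** 13 steps in total. The longest linear sequence is 9 steps (steps 1–7, 12, 13); the side-chain acid takes 4 steps (8–11).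

**Steps most likely to fail**

1. Step 5. The 1,2-disubstituted alkene may insert into the cobalt–alkyne complex too slowly, so that decomplexation or alkyne oligomerisation outruns cyclisation, and the facial bias from the single C4 methyl may be incomplete. The fallback changes how C7 is set and sets out from 1. Amination with allylamine should give the N-allyl amino alcohol F1, carbamoylation the hydroxy carbamate F2, TEMPO oxidation the aldehyde F3 and Ohira–Bestmann homologation the N-allyl enyne F4, whose terminal alkene is a much better cyclisation partner. Its hexacarbonyldicobalt complex F5 should cyclise under the conditions of step 5 to the C7-unsubstituted enone F6. Kinetic deprotonation at C7 (LDA, THF, −78 °C) gives the cross-conjugated lithium enolate F7, which should be methylated by MeI on the face away from the C7a–C1 bond. The route is rejoined at 9; epimers at C7 or C7a can be equilibrated toward 9 with DBU.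

2. Step 12. Displacement at the hindered C6 oxyphosphonium next to the C7 methyl may be slow with a weakly acidic enoic acid, so that elimination toward C5 or C7, or acyl transfer with retention, competes. The fallback replaces the redox condensation by a preformed leaving group and sets out from 12. MsCl/Et3N (CH2Cl2, 0 °C) should give the C6 mesylate F8, whose concave-face leaving group cannot be reached by the ring nitrogen from the rear. Heating F8 with the cesium carboxylate F9 (from 18 and Cs2CO3) in DMF at 60 °C should give the ester by SN2 inversion. The route is rejoined at 19.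

3. Step 7. Hydride may add to the C6 ketone from both faces, because convex-face approach is syn to the adjacent C7 methyl, giving C6-epimeric amino alcohols that are hard to separate.

Further compounds
F1 | step 5 | (2S)-2-methyl-3-(prop-2-en-1-ylamino)propan-1-ol | OC[C@@H](C)CNCC=C
F2 | step 5 | methyl N-[(2S)-3-hydroxy-2-methylpropyl]-N-(prop-2-en-1-yl)carbamate | OC[C@@H](C)CN(C(=O)OC)CC=C
F3 | step 5 | methyl N-[(2S)-2-methyl-3-oxopropyl]-N-(prop-2-en-1-yl)carbamate | O=C[C@@H](C)CN(C(=O)OC)CC=C
F4 | step 5 | methyl N-[(2R)-2-methylbut-3-yn-1-yl]-N-(prop-2-en-1-yl)carbamate | C#C[C@@H](C)CN(C(=O)OC)CC=C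
F5 | step 5 | hexacarbonyldicobalt complex of the alkyne of F4 | O=C=[Co]12(=C=O)(=C=O)[Co]3(=C=O)(=C=O)(=C=O)C1([H])C23[C@@H](C)CN(C(=O)OC)CC=C
F6 | step 5 | methyl (4R,7aS)-4-methyl-6-oxo-1,3,4,6,7,7a-hexahydro-2H-cyclopenta[c]pyridine-2-carboxylate | O=C1C=C2[C@@H](CN(C(=O)OC)C[C@@H]2C)C1
F7 | step 5 | lithium enolate of F6 (C6–OLi, C6=C7) | [Li]OC1=C[C@@H]2CN(C(=O)OC)C[C@H](C)C2=C1
F8 | step 12 | (4R,4aS,6S,7S,7aR)-2,4,7-trimethyloctahydro-1H-cyclopenta[c]pyridin-6-yl methanesulfonate | CS(=O)(=O)O[C@H]1C[C@@H]2[C@@H](CN(C)C[C@@H]2C)[C@@H]1C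
F9 | step 12 | cesium (2E,6S)-8-[(tert-butyldimethylsilyl)oxy]-2,6-dimethyloct-2-enoate | [Cs+].[O-]C(=O)/C(C)=C/CC[C@H](C)CCO[Si](C)(C)C(C)(C)C
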